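**Retrosynthetic overview**
1. Feature: in ring A the quaternary C5 (methyl C14) lies between C4 and C10. This is the ipso-carbon/two-β-carbon pattern of a 4,4-disubstituted cyclohexa-2,5-dienone, and the oxygenated C9 of ring B is bonded to C10 where an acyl anion would add.
2. Key disconnection C9–C10 (ring B): carbene-catalysed intramolecular Stetter desymmetrisation of the achiral aldehyde 4. It sets C5 (absolute) and C10 (cis, corrected later).
3. Ring order: ring A comes from p-cresol (C5–C6 by oxidative allylation, C9 by hydroformylation). Ring B closes second, in step 3.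
4. Ring A afterwards: C15 by cuprate addition to the surviving enone of the folded cis-decalin, O3 by Rubottom oxidation, removal of O2 (Barton–McCombie), then C10 epimerisation through the C9 ketone.
5. Ring B afterwards: the C9 oxygen is kept as an enol silane and hydroboration–oxidation puts a ketone at C8. C9 and C7 are then equilibrated to equatorial, C11–C13 come from 2-bromopropene (Pd α-alkenylation), C8 is set by LiBH(s-Bu)3, and the esters come from hex-2-ynoic acid and semi-hydrogenation.

Key step: step 3

Convention: eremophilane numbering is used throughout (ring A C1–C5, C10; ring B C5–C10; C14 on C5, C15 on C4, C11–C13 on C7). β is the face of the decalin that carries C14 and α is the opposite face.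
Assumption: the sense of induction of the triazolium catalyst in a six-membered closure cannot be derived safely from the five-membered cases, so the (5aS,10bR) antipode is written and its commercial mirror image is taken if a test run gives ent-5.

**Step 1**
Reactants: 1 p-cresol (4-methylphenol); 2 allyltrimethylsilane
Product: 3 4-allyl-4-methylcyclohexa-2,5-dien-1-one
Conditions: PhI(OAc)2 (1.1 equiv), 2 (4 equiv), (CF3)2CHOH, 0 to 23 °C
Reagents that add atoms: allyltrimethylsilane (2), C=CC[Si](C)(C)C
Why: Oxidative dearomatisation of a 4-alkylphenol by trivalent iodine in a non-nucleophilic fluoroalcohol gives a phenoxenium-type species that the allylsilane captures at the para carbon (oxidative Hosomi–Sakurai allylation), which forms the C5–C6 bond and the still achiral quaternary C5 in one operation.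

**Step 2**
Reactants: 3 4-allyl-4-methylcyclohexa-2,5-dien-1-one
Product: 4 4-methyl-4-(4-oxobutyl)cyclohexa-2,5-dien-1-one
Conditions: CO/H2 (1:1, 10 bar), Rh(acac)(CO)2 (1 mol%), Xantphos (2 mol%), toluene, 70 °C
Reagents that add atoms: carbon monoxide, [C-]#[O+]
Why: Linear-selective rhodium-catalysed hydroformylation with a wide-bite-angle diphosphine places the formyl carbon C9 on the terminal alkene carbon, the branching at C5 reinforcing the linear preference and the electron-poor disubstituted dienone bonds staying inert.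

**Step 3**
Reactants: 4 4-methyl-4-(4-oxobutyl)cyclohexa-2,5-dien-1-one
Product: 5 (4aR,8aS)-4a-methyl-2,3,4,4a,8,8a-hexahydronaphthalene-1,7-dione (cis-fused 5β-methyl-10βH-decal-3-ene-2,9-dione)
Conditions: (5aS,10bR)-2-(pentafluorophenyl)-5a,10b-dihydro-4H,6H-indeno[2,1-b][1,2,4]triazolo[4,3-d][1,4]oxazin-2-ium tetrafluoroborate (20 mol%), KN(SiMe3)2 (18 mol%), toluene (0.02 M), 23 °C
Reagents that add atoms: none
Why: Proposed new method: the free triazolylidene adds to the C9 aldehyde, a proton shift gives the Breslow-type enaminol (acyl-anion equivalent), its C9 adds to the β-carbon C10 of one enone arm, and proton transfer with loss of the carbene leaves the C9 ketone and, after protonation at C1, the C2 ketone next to the untouched C3=C4 enone. The closest known reaction type is the carbene-catalysed desymmetrising intramolecular Stetter reaction of 4,4-disubstituted cyclohexadienones, shown so far for five-membered closures through heteroatom tethers, together with aliphatic intramolecular Stetter closures of six-membered carbocycles onto acyclic acceptors. Ring B closes in the 6-exo-trig mode. C5 becomes stereogenic by the choice between the two enantiotopic enone arms, which only the indane wall and the N-aryl group of the catalyst can make, whereas C10 is fixed by the tether, since C9 can reach C10 only on the face of ring A that carries C6, so that H10 ends cis to C14. The step needs 1,4-acyl transfer to outrun aldol, C8-enolate Michael and acyloin pathways of the enolisable aldehyde; the substrate helps through two equivalent, unhindered, doubly activated β-carbons held in reach by a three-methylene tether on a quaternary carbon, and the conditions help through preformed carbene without excess base and high dilution.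

**Step 4**
Reactants: 5 cis-fused 5β-methyl-10βH-decal-3-ene-2,9-dione
Product: 6 4β,5β-dimethyl-2-(trimethylsilyloxy)-10βH-decal-2-en-9-one
Conditions: Me2CuLi (from MeLi and CuBr·SMe2), Me3SiCl, Et2O–THF, −78 °C; Et3N, cold aqueous NaHCO3 work-up
Reagents that add atoms: lithium dimethylcuprate, [Li+].C[Cu-]C; chlorotrimethylsilane, C[Si](C)(C)Cl
Why: Gilman cuprate 1,4-addition with in situ silyl trapping, in which axial attack on C4 is open only from the β face because the α trajectory would be 1,3-diaxial to C9 of the folded cis-decalin, so that C15 enters cis to C14, the saturated C9 ketone is left alone at −78 °C and the C2=C3 enol silane fixes the regiochemistry for step 5.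

**Step 5**
Reactants: 6 4β,5β-dimethyl-2-(trimethylsilyloxy)-10βH-decal-2-en-9-one
Product: 8 3α-hydroxy-4β,5β-dimethyl-10βH-decalin-2,9-dione, via 3α-trimethylsilyloxy dione 7 (not isolated)
Conditions: mCPBA (1.05 equiv), CH2Cl2, −20 °C; then citric acid (cat.), MeOH, 23 °C
Reagents that add atoms: 3-chloroperbenzoic acid, O=C(OO)c1cccc(Cl)c1
Why: Rubottom oxidation, in which the peracid reaches the nucleophilic C3 from the α face, anti to the axial C14 methyl that stands 1,3 to C3, silyl migration gives 7 and methanolysis frees the equatorial 3α-alcohol, which is also the more stable epimer of this still epimerisable centre.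

**Step 6**
Reactants: 8 3α-hydroxy-4β,5β-dimethyl-10βH-decalin-2,9-dione
Product: 9 3α-(tert-butyldimethylsilyloxy)-4β,5β-dimethyl-10βH-decalin-2,9-dione
Conditions: t-BuMe2SiCl, imidazole, DMF, 23 to 40 °C
Reagents that add atoms: tert-butyldimethylsilyl chloride, CC(C)(C)[Si](C)(C)Cl
Why: Standard silyl ether formation on a secondary alcohol under weakly basic conditions that avoid an α-ketol shift and touch no stereocentre.

**Step 7**
Reactants: 9 3α-(tert-butyldimethylsilyloxy)-4β,5β-dimethyl-10βH-decalin-2,9-dione
Product: 10 2α-hydroxy-3α-(tert-butyldimethylsilyloxy)-4β,5β-dimethyl-10βH-decalin-9-one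
Conditions: NaBH4 (0.5 equiv), CH2Cl2–MeOH, −78 °C; AcOH quench
Reagents that add atoms: none
Why: Chemoselective borohydride reduction, in which the α-silyloxy ketone at C2 is inductively activated while C9 is flanked by the ring fusion, hydride arrives from the convex β face because the α face of C2 is covered by axial C9, the 2α-alkoxide can mask C9 reversibly against over-reduction, and the new centre is erased in step 9.

**Step 8**
Reactants: 10 2α-hydroxy-3α-(tert-butyldimethylsilyloxy)-4β,5β-dimethyl-10βH-decalin-9-one
Product: 11 O-[3α-(tert-butyldimethylsilyloxy)-4β,5β-dimethyl-9-oxo-10βH-decalin-2α-yl] imidazole-1-carbothioate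
Conditions: 1,1'-thiocarbonyldiimidazole, DMAP (cat.), toluene, 90 °C
Reagents that add atoms: 1,1'-thiocarbonyldiimidazole, S=C(n1ccnc1)n1ccnc1
Why: Neutral thioacylation (first half of the Barton–McCombie sequence), preferred to xanthate formation with strong base so that neither O3-to-O2 silyl migration nor enolisation at C9 occurs, any ring–chain tautomerism of 10 draining through the open hydroxy ketone.

**Step 9**
Reactants: 11 the 2α-imidazolylthiocarbonyl derivative
Product: 12 3α-(tert-butyldimethylsilyloxy)-4β,5β-dimethyl-10βH-decalin-9-one (cis-fused)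
Conditions: Bu3SnH, AIBN (cat.), toluene, 100 °C
Reagents that add atoms: none
Why: Barton–McCombie deoxygenation, in which the stannyl radical adds to C=S, the secondary C2 radical is released and takes hydrogen from the stannane, which completes the move of the ring A oxygen from C2 to C3 and leaves the ketone and the silyl ether untouched.

**Step 10**
Reactants: 12 cis-fused 3α-(tert-butyldimethylsilyloxy)-4β,5β-dimethyl-10βH-decalin-9-one
Product: 13 trans-fused 3α-(tert-butyldimethylsilyloxy)-4β,5β-dimethyl-10αH-decalin-9-one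
Conditions: NaOMe (0.3 equiv), MeOH–THF, 23 °C; residual 12 separated and resubmitted
Reagents that add atoms: none
Why: Base-catalysed epimerisation α to the C9 ketone under thermodynamic control, which should favour the trans-decalin because it keeps C15 and O3 equatorial, whereas one chair–chair form of the cis isomer makes C15 and O3 axial (O3 syn-axial to C6) and the other makes C9 axial on ring A and C4 axial on ring B.

**Step 11**
Reactants: 13 trans-fused 3α-(tert-butyldimethylsilyloxy)-4β,5β-dimethyl-10αH-decalin-9-one
Product: 15 3α-(tert-butyldimethylsilyloxy)-9-(triisopropylsilyloxy)-4β,5β-dimethyl-10αH-decal-8-ene, via lithium Δ8-enolate 14 (not isolated)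
Conditions: LiN(i-Pr)2, THF, −78 °C; i-Pr3SiOTf, −78 to 0 °C
Reagents that add atoms: triisopropylsilyl triflate, CC(C)[Si](OS(=O)(=O)C(F)(F)F)(C(C)C)C(C)C
Why: Kinetic enolate formation and O-silylation, in which the amide base removes the accessible axial H8α rather than the tertiary H10, so that C10 is not disturbed and the C9 oxygen delivered by the key step is kept as a robust silyl ether.

**Step 12**
Reactants: 15 the Δ8 triisopropylsilyl enol ether
Product: 17 3α-(tert-butyldimethylsilyloxy)-9β-(triisopropylsilyloxy)-4β,5β-dimethyl-10αH-decalin-8α-ol, via 8α-borane 16 (not isolated)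
Conditions: BH3·THF, THF, 0 to 23 °C; then NaOH, H2O2, 0 °C
Reagents that add atoms: hydrogen peroxide, OO; borane (boron stays only in 16), B
Why: Hydroboration–oxidation of a silyl enol ether, in which boron goes to the β-carbon C8 for electronic reasons and syn addition occurs from the α face opposite the axial C14 methyl to give the trans 8α-ol/9β-silyl ether, the facial outcome being uncritical because C8 and C9 are reset in steps 13, 14 and 17.

**Step 13**
Reactants: 17 the 8α-ol
Product: 18 3α-(tert-butyldimethylsilyloxy)-9β-(triisopropylsilyloxy)-4β,5β-dimethyl-10αH-decalin-8-one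
Conditions: Dess–Martin periodinane, CH2Cl2, 23 °C
Reagents that add atoms: none
Why: Dess–Martin oxidation of a hindered axial secondary alcohol under neutral conditions, which moves the ring B carbonyl to C8 while the C9–O bond stays in place.

**Step 14**
Reactants: 18 the 9β-silyloxy 8-ketone
Product: 19 3α-(tert-butyldimethylsilyloxy)-9α-(triisopropylsilyloxy)-4β,5β-dimethyl-10αH-decalin-8-one
Conditions: NaOMe (0.3 equiv), MeOH–THF, 40 °C
Reagents that add atoms: none
Why: Thermodynamic epimerisation α to the C8 ketone, driven by relief of the 1,3-diaxial clash between the 9β-silyloxy group and C14, and chosen because direct hydride reduction of the C9 ketone of 13 would come from the α face and give the axial 9β-alcohol, the bulky triisopropylsilyl group resisting O-to-O migration in the enediolate.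

**Step 15**
Reactants: 19 the 9α-silyloxy 8-ketone; 20 2-bromopropene
Product: 22 3α-(tert-butyldimethylsilyloxy)-9α-(triisopropylsilyloxy)-10αH-eremophil-11-en-8-one as a C7 epimer mixture, via lithium Δ7-enolate 21 (not isolated)
Conditions: LiN(SiMe3)2 (2.2 equiv), Pd(P(t-Bu)3)2 (5 mol%), 20 (1.5 equiv), toluene–THF, 23 to 40 °C; AcOH quench at −78 °C
Reagents that add atoms: 2-bromopropene (20), C=C(C)Br
Why: Palladium-catalysed α-alkenylation of a ketone enolate (oxidative addition of the alkenyl bromide to zerovalent palladium, transmetalation with the lithium enolate, reductive elimination), in which only C7 offers an unhindered enolisable methylene, the second equivalent of base stores the more acidic product as its dienolate and cold acetic acid protonates it at the α-carbon so that the new double bond stays out of conjugation.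

**Step 16**
Reactants: 22 the C7 epimer mixture
Product: 23 7α-isopropenyl ketone, 3α-(tert-butyldimethylsilyloxy)-9α-(triisopropylsilyloxy)-7βH,10αH-eremophil-11-en-8-one
Conditions: DBU (0.2 equiv), CH2Cl2, 23 °C, short contact time
Reagents that add atoms: none
Why: Thermodynamic epimerisation through the dienolate, whose fast α-protonation funnels the material into the equatorial 7α-isomer because an axial 7β-isopropenyl group is 1,3-diaxial to C14, the mild base and short time keeping the slower γ-protonation to the conjugated isopropylidene ketone at bay.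

**Step 17**
Reactants: 23 the 7α-isopropenyl 8-ketone
Product: 24 3α-(tert-butyldimethylsilyloxy)-9α-(triisopropylsilyloxy)-10αH-eremophil-11-en-8α-ol
Conditions: LiBH(s-Bu)3, THF, −78 °C; then NaOH, H2O2, 0 °C
Reagents that add atoms: none
Why: Bulky trialkylborohydride reduction, in which the reagent avoids the axial α trajectory past H6α and H10α and attacks C8 equatorially from the β side, giving the axial 8α-alcohol between the two equatorial neighbours.

**Step 18**
Reactants: 24 the bis-silyl ether
Product: 25 10αH-eremophil-11-ene-3α,8α,9α-triol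
Conditions: Bu4NF (5 equiv), THF, 23 to 50 °C
Reagents that add atoms: none
Why: Fluoride-induced cleavage of both silyl ethers in one operation on a substrate that has no base-sensitive group, so that any silyl migration on the way is without consequence.

**Step 19**
Reactants: 25 10αH-eremophil-11-ene-3α,8α,9α-triol; 26 hex-2-ynoic acid
Product: 27 8α-hydroxy-10αH-eremophil-11-ene-3α,9α-diyl bis(hex-2-ynoate)
Conditions: 26 (2.2 equiv), DCC, DMAP (0.1 equiv), CH2Cl2, −20 to 0 °C
Reagents that add atoms: hex-2-ynoic acid (26), CCCC#CC(=O)O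
Why: Steglich esterification with site selection by sterics, the two equatorial hydroxyls at C3 and C9 reacting before the axial 8α-hydroxyl, which is flanked by two equatorial substituents and by the syn-axial H6α and H10α, and the ynoate avoiding the Z-to-E drift that an activated (Z)-enoic acid would suffer.

**Step 20**
Reactants: 27 the bis(hex-2-ynoate)
Product: 28 CNP0420276.1, 8α-hydroxy-10αH-eremophil-11-ene-3α,9α-diyl bis[(Z)-hex-2-enoate]
Conditions: H2 (1 atm), Pd/CaCO3 poisoned with Pb(OAc)2, quinoline, EtOAc, 23 °C, stopped after two equivalents of H2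
Reagents that add atoms: none
Why: Lindlar semi-hydrogenation, in which syn delivery of hydrogen to each alkyne gives both (Z)-enoates while the 1,1-disubstituted isopropenyl group is not reduced on the poisoned catalyst.

**Compound list**
1 | p-cresol (4-methylphenol) | Cc1ccc(O)cc1 | starting material
2 | allyltrimethylsilane | C=CC[Si](C)(C)C | starting material
3 | 4-allyl-4-methylcyclohexa-2,5-dien-1-one | C=CCC1(C)C=CC(=O)C=C1 | intermediate
4 | 4-methyl-4-(4-oxobutyl)cyclohexa-2,5-dien-1-one | O=CCCCC1(C)C=CC(=O)C=C1 | intermediate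
5 | (4aR,8aS)-4a-methyl-2,3,4,4a,8,8a-hexahydronaphthalene-1,7-dione (cis-fused 5β-methyl-10βH-decal-3-ene-2,9-dione) | C1C[C@]2(C)C=CC(=O)C[C@@H]2C(=O)C1 | intermediate
6 | 4β,5β-dimethyl-2-(trimethylsilyloxy)-10βH-decal-2-en-9-one | C1C[C@]2(C)[C@@H](C)C=C(O[Si](C)(C)C)C[C@@H]2C(=O)C1 | intermediate
7 | 3α-(trimethylsilyloxy)-4β,5β-dimethyl-10βH-decalin-2,9-dione | C1C[C@]2(C)[C@@H](C)[C@H](O[Si](C)(C)C)C(=O)C[C@@H]2C(=O)C1 | intermediate
8 | 3α-hydroxy-4β,5β-dimethyl-10βH-decalin-2,9-dione | C1C[C@]2(C)[C@@H](C)[C@H](O)C(=O)C[C@@H]2C(=O)C1 | intermediate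
9 | 3α-(tert-butyldimethylsilyloxy)-4β,5β-dimethyl-10βH-decalin-2,9-dione | C1C[C@]2(C)[C@@H](C)[C@H](O[Si](C)(C)C(C)(C)C)C(=O)C[C@@H]2C(=O)C1 | intermediate
10 | 2α-hydroxy-3α-(tert-butyldimethylsilyloxy)-4β,5β-dimethyl-10βH-decalin-9-one | C1C[C@]2(C)[C@@H](C)[C@H](O[Si](C)(C)C(C)(C)C)[C@H](O)C[C@@H]2C(=O)C1 | intermediate
11 | 2α-O-(imidazol-1-ylthiocarbonyl) derivative of 10 | C1C[C@]2(C)[C@@H](C)[C@H](O[Si](C)(C)C(C)(C)C)[C@H](OC(=S)n3ccnc3)C[C@@H]2C(=O)C1 | intermediate
12 | cis-fused 3α-(tert-butyldimethylsilyloxy)-4β,5β-dimethyl-10βH-decalin-9-one | C1C[C@]2(C)[C@@H](C)[C@H](O[Si](C)(C)C(C)(C)C)CC[C@@H]2C(=O)C1 | intermediate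
13 | trans-fused 3α-(tert-butyldimethylsilyloxy)-4β,5β-dimethyl-10αH-decalin-9-one | C1C[C@]2(C)[C@@H](C)[C@H](O[Si](C)(C)C(C)(C)C)CC[C@H]2C(=O)C1 | intermediate
14 | lithium Δ8-enolate of 13 | [Li+].C1C[C@]2(C)[C@@H](C)[C@H](O[Si](C)(C)C(C)(C)C)CC[C@H]2C([O-])=C1 | intermediate
15 | 3α-(tert-butyldimethylsilyloxy)-9-(triisopropylsilyloxy)-4β,5β-dimethyl-10αH-decal-8-ene | C1C[C@]2(C)[C@@H](C)[C@H](O[Si](C)(C)C(C)(C)C)CC[C@H]2C(O[Si](C(C)C)(C(C)C)C(C)C)=C1 | intermediate
16 | 8α-boryl-9β-(triisopropylsilyloxy) adduct of 15 | C1C[C@]2(C)[C@@H](C)[C@H](O[Si](C)(C)C(C)(C)C)CC[C@H]2[C@@H](O[Si](C(C)C)(C(C)C)C(C)C)[C@@H]1B | intermediate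
17 | 3α-(tert-butyldimethylsilyloxy)-9β-(triisopropylsilyloxy)-4β,5β-dimethyl-10αH-decalin-8α-ol | C1C[C@]2(C)[C@@H](C)[C@H](O[Si](C)(C)C(C)(C)C)CC[C@H]2[C@@H](O[Si](C(C)C)(C(C)C)C(C)C)[C@@H]1O | intermediate
18 | 3α-(tert-butyldimethylsilyloxy)-9β-(triisopropylsilyloxy)-4β,5β-dimethyl-10αH-decalin-8-one | C1C[C@]2(C)[C@@H](C)[C@H](O[Si](C)(C)C(C)(C)C)CC[C@H]2[C@@H](O[Si](C(C)C)(C(C)C)C(C)C)C1=O | intermediate
19 | 3α-(tert-butyldimethylsilyloxy)-9α-(triisopropylsilyloxy)-4β,5β-dimethyl-10αH-decalin-8-one | C1C[C@]2(C)[C@@H](C)[C@H](O[Si](C)(C)C(C)(C)C)CC[C@H]2[C@H](O[Si](C(C)C)(C(C)C)C(C)C)C1=O | intermediate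
20 | 2-bromopropene | C=C(C)Br | starting material
21 | lithium Δ7-enolate of 19 | [Li+].[O-]C1=CC[C@]2(C)[C@@H](C)[C@H](O[Si](C)(C)C(C)(C)C)CC[C@H]2[C@@H]1O[Si](C(C)C)(C(C)C)C(C)C | intermediate
22 | 3α-(tert-butyldimethylsilyloxy)-9α-(triisopropylsilyloxy)-10αH-eremophil-11-en-8-one, C7 epimer mixture | C=C(C)C1C[C@]2(C)[C@@H](C)[C@H](O[Si](C)(C)C(C)(C)C)CC[C@H]2[C@H](O[Si](C(C)C)(C(C)C)C(C)C)C1=O | intermediate
23 | 7α-isopropenyl epimer of 22 (7βH,10αH) | C=C(C)[C@@H]1C[C@]2(C)[C@@H](C)[C@H](O[Si](C)(C)C(C)(C)C)CC[C@H]2[C@H](O[Si](C(C)C)(C(C)C)C(C)C)C1=O | intermediate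
24 | 3α-(tert-butyldimethylsilyloxy)-9α-(triisopropylsilyloxy)-10αH-eremophil-11-en-8α-ol | C=C(C)[C@@H]1C[C@]2(C)[C@@H](C)[C@H](O[Si](C)(C)C(C)(C)C)CC[C@H]2[C@H](O[Si](C(C)C)(C(C)C)C(C)C)[C@@H]1O | intermediate
25 | 10αH-eremophil-11-ene-3α,8α,9α-triol | C=C(C)[C@@H]1C[C@]2(C)[C@@H](C)[C@H](O)CC[C@H]2[C@H](O)[C@@H]1O | intermediate
26 | hex-2-ynoic acid | CCCC#CC(=O)O | starting material
27 | 8α-hydroxy-10αH-eremophil-11-ene-3α,9α-diyl bis(hex-2-ynoate) | C=C(C)[C@@H]1C[C@]2(C)[C@@H](C)[C@H](OC(=O)C#CCCC)CC[C@H]2[C@H](OC(=O)C#CCCC)[C@@H]1O | intermediate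
28 | CNP0420276.1, 8α-hydroxy-10αH-eremophil-11-ene-3α,9α-diyl bis[(Z)-hex-2-enoate] | C=C(C)[C@@H]1C[C@]2(C)[C@@H](C)[C@H](OC(=O)/C=C\CCC)CC[C@H]2[C@H](OC(=O)/C=C\CCC)[C@@H]1O | target

**Total step count:** 20. **Longest linear sequence:** 20 (fully linear from p-cresol).

**Steps most likely to fail**

1. Step 3 (Stetter desymmetrisation).
 - Risk: the six-membered closure may be slow. The enolisable aldehyde would then be consumed by aldol, enolate Michael or acyloin pathways, or the catalyst may discriminate poorly between the two enone arms.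
 - Fallback: it uses known chemistry, sets out from 4, returns at 5 and still closes the C9–C10 bond.
 - Wittig homologation of 4 with Ph3P=CHOMe gives the enol ether 4-(5-methoxypent-4-en-1-yl)-4-methylcyclohexa-2,5-dien-1-one F1.
 - Aqueous acid hydrolyses it to 5-(1-methyl-4-oxocyclohexa-2,5-dien-1-yl)pentanal F2.
 - A diarylprolinol silyl ether then effects the established enamine-catalysed desymmetrising intramolecular Michael addition of a dienone-tethered aldehyde. In this step C9 is the α-carbon of the aldehyde, and the product is cis-fused 9-formyl-5β-methyl-10βH-decal-3-en-2-one F3.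
 - Condensation with morpholine gives the enamine 5β-methyl-9-(morpholinomethylidene)-10βH-decal-3-en-2-one F4.
 - Its electron-rich double bond is cleaved by O2 with CuCl. This excises the extra carbon and leaves the C9 ketone of 5.

2. Step 15 (α-alkenylation).
 - Risk: coupling at C7, which is flanked by the neopentyl-type C6, may be sluggish. β-Hydride elimination from the palladium enolate may compete, or the new double bond may migrate into conjugation under the basic conditions.
 - Fallback: it sets out from 19 and returns at 22, replacing the cross-coupling by aldol condensation and deconjugation.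
 - The zinc enolate of 19 (LiN(i-Pr)2, then ZnCl2) adds to acetone to give the aldol 7-(2-hydroxypropan-2-yl) ketone F5.
 - Mesylation with MsCl/Et3N followed by DBU gives the conjugated 7(11)-en-8-one (isopropylidene ketone) F6.
 - γ-Deprotonation with KOt-Bu in THF and kinetic α-protonation of the extended dienolate with AcOH at −78 °C moves the double bond to the isopropenyl position. This gives 22, which step 16 equilibrates as before.

3. Step 19 (selective bis-acylation).
 - Risk: the rate difference between the hindered equatorial 9α-hydroxyl and the axial 8α-hydroxyl may be too small. This would lead to acylation at O8, over-acylation or acyl migration across the cis-diol.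
 - Fallback: it sets out from 24 and returns at 27, blocking O8 with a group that cannot migrate.
 - 24 is etherified with 4-methoxybenzyl trichloroacetimidate and La(OTf)3 (cat.) to give the 8α-(4-methoxybenzyl) ether F7.
 - Bu4NF frees the 3α,9α-diol F8.
 - Exhaustive Steglich esterification with 26 gives the 8α-(4-methoxybenzyloxy) bis(hex-2-ynoate) F9.
 - DDQ in buffered wet CH2Cl2 removes the benzyl ether to give 27.

**Further compounds**
F1 | step 3 | 4-(5-methoxypent-4-en-1-yl)-4-methylcyclohexa-2,5-dien-1-one (E/Z mixture) | COC=CCCCC1(C)C=CC(=O)C=C1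
F2 | step 3 | 5-(1-methyl-4-oxocyclohexa-2,5-dien-1-yl)pentanal | O=CCCCCC1(C)C=CC(=O)C=C1
F3 | step 3 | cis-fused 9-formyl-5β-methyl-10βH-decal-3-en-2-one (C9 configuration immaterial) | C1C[C@]2(C)C=CC(=O)C[C@@H]2C(C=O)C1
F4 | step 3 | 5β-methyl-9-(morpholinomethylidene)-10βH-decal-3-en-2-one | C1C[C@]2(C)C=CC(=O)C[C@@H]2C(=CN3CCOCC3)C1
F5 | step 15 | 7-(2-hydroxypropan-2-yl)-3α-(tert-butyldimethylsilyloxy)-9α-(triisopropylsilyloxy)-4β,5β-dimethyl-10αH-decalin-8-one (C7 configuration immaterial) | CC(C)(O)C1C[C@]2(C)[C@@H](C)[C@H](O[Si](C)(C)C(C)(C)C)CC[C@H]2[C@H](O[Si](C(C)C)(C(C)C)C(C)C)C1=O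
F6 | step 15 | 3α-(tert-butyldimethylsilyloxy)-9α-(triisopropylsilyloxy)-10αH-eremophil-7(11)-en-8-one | CC(C)=C1C[C@]2(C)[C@@H](C)[C@H](O[Si](C)(C)C(C)(C)C)CC[C@H]2[C@H](O[Si](C(C)C)(C(C)C)C(C)C)C1=O
F7 | step 19 | 8α-(4-methoxybenzyloxy)-3α-(tert-butyldimethylsilyloxy)-9α-(triisopropylsilyloxy)-10αH-eremophil-11-ene | C=C(C)[C@@H]1C[C@]2(C)[C@@H](C)[C@H](O[Si](C)(C)C(C)(C)C)CC[C@H]2[C@H](O[Si](C(C)C)(C(C)C)C(C)C)[C@@H]1OCc3ccc(OC)cc3
F8 | step 19 | 8α-(4-methoxybenzyloxy)-10αH-eremophil-11-ene-3α,9α-diol | C=C(C)[C@@H]1C[C@]2(C)[C@@H](C)[C@H](O)CC[C@H]2[C@H](O)[C@@H]1OCc3ccc(OC)cc3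
F9 | step 19 | 8α-(4-methoxybenzyloxy)-10αH-eremophil-11-ene-3α,9α-diyl bis(hex-2-ynoate) | C=C(C)[C@@H]1C[C@]2(C)[C@@H](C)[C@H](OC(=O)C#CCCC)CC[C@H]2[C@H](OC(=O)C#CCCC)[C@@H]1OCc3ccc(OC)cc3
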